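**Last readings.** Both runs stop where the question stops.

in all of them: electrophile 0.30 M
- spring: nucleophile 0.34 M; run made earlier
- dusk: nucleophile 0.92 M; run made earlier
- Tuesday's: nucleophile 0.450 M; time 2.0 min
- Sunday's: nucleophile 0.300 M; time 2.0 min
- Saturday's: nucleophile 0.670 M; time 2.0 min

| run | time / s | electrophile / % | target / % |
|---|---|---|---|
| spring | 10.0 | 71.9 | 5.2 |
| spring | 20.0 | 64.9 | 7.2 |
| spring | 30.0 | 63.2 | 9.1 |
| spring | 60.0 | 58.2 | 14.4 |
| spring | 120 | 50.9 | 14.0 |
| dusk | 25.0 | 53.0 | 22.2 |
| dusk | 50.0 | 42.6 | 29.8 |
| dusk | 80.0 | 33.2 | 31.9 |
| dusk | 90.0 | 30.3 | 33.4 |
| dusk | 120 | 25.8 | 28.5 |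

(scatter of a reading: 1 percentage point)

* part of the electrophile that has reacted at the end, Tuesday's
* part of the electrophile that has reacted at the end, Sunday's
* part of the electrophile that has reacted at the end, Saturday's
* what raising the concentration of nucleophile from its lowest to its highest value here does to the part of the electrophile that has reacted (changes below 5 percentage points count as none) (it rises / it falls / no change)

- steps under discussion: electrophile + nucleophile -> acid set free + target; nucleophile + acid set free <-> protonated nucleophile; target <-> isomer of the product; target -> over-reaction product; electrophile <-> dormant form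
- what has gone from electrophile into another species counts as reacted, even if it can come back

**First way.** Reacted counts whatever has left the electrophile, so each answer is the complement of the electrophile left. At 120 s, the asked time, the spring run holds 50.9 % and the dusk run 25.8 %. Take the logarithm of electrophile left as a straight line in the nucleophile charged. The slope between the two runs is 1.17 L mol⁻¹. This is the nucleophile sensitivity: the fall in that logarithm, at the asked time, per unit of nucleophile charged. It gives 55.3 % reacted for Tuesday's, 46.7 % for Sunday's and 65.4 % for Saturday's. From Sunday's to Saturday's that is a rise of 19 percentage points, beyond the margin.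

**Second way.** A single run also offers a slope. The spring run falls from 63.2 % at 30.0 s to its last reading. Scaled to the asked time and divided by its charge, that gives 0.849 L mol⁻¹. The dusk run, from 53.0 % at 25.0 s, gives 0.988 L mol⁻¹. Stepped from the dusk reading, this puts Saturday's at 67.0 %, which is 1.6 points above the first way.

**Which cheats.** The two values for Saturday's both rest on the last dusk reading, so their closeness is no check. The slopes are the test, and they part. The late slope cheats: it divides a late rate by the charge, yet the steps let nucleophile go into target and, through the acid set free, into its protonated form. The first way spans whole runs, early and late stretches together, so it is the reckoning kept.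

**The result.** The forecast gave 55 %, 47 % and 65 % and said it rises, holding that “electrophile reacted uses two nucleophiles”. The flasks give 56.7 % for Tuesday's, 48.7 % for Sunday's and 66.6 % for Saturday's, and it rises by 18 points. Sunday's keeps half of its nucleophile free at the end. Stepped from Sunday's result, the sensitivity puts Saturday's at 66.8 % reacted.

    electrophile + nucleophile → acid set free + target (k = 0.0180 L mol⁻¹ s⁻¹)
    nucleophile + acid set free ⇌ protonated nucleophile, settled at all times (K = 130 L mol⁻¹)
    target ⇌ isomer of the product (K = 17.0, k = 6.20 × 10⁻⁴ s⁻¹)
    target → over-reaction product (k = 0.0100 s⁻¹)
    electrophile ⇌ dormant form (K = 0.410, k = 0.0470 s⁻¹)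

**Further flask.** A flask like Saturday's with 2.7 M of nucleophile is close to pseudo-first-order. Stepped from Saturday's result, the sensitivity leaves 3.10 % electrophile. The computed flask holds 2.43 %, with 97.6 % reacted.

The readings were generated by integration for an exercise; noise was put on by code.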